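**Retrosynthetic overview**
1. Target 17 ⇐ 15: the 6β-acetoxy 7-ketone is unmasked last from a C6=C7 enol acetate (epoxidation, then thermal 1,2-acyloxy shift with inversion at C6).
2. 15 ⇐ 13: ring D (C9–C11–C12–C13–C14) is closed by a samarium Barbier addition of C12 (primary iodide) to the C13 methyl ketone, which also sets the C13 carbinol.
3. 13 ⇐ 9 ⇐ 8: the cyclobutane (C8–C15, C9–C14) comes from an intramolecular enone–olefin [2+2] in which the four-carbon unit is tied to O–C12 as a mixed ketal at C13; this oxane ring is not in the target and is opened before step 11.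
4. 8 ⇐ 6 ⇐ (+)-sclareolide 1 (rings A/B with C5 and C10) plus 2-methoxy-1,3-butadiene 7; ring order: A/B from the chiral pool → cyclobutane with temporary oxane → ring D.
5. Enabling feature: on the cyclobutane the C14 acetyl group (C13=O) and the C9 two-carbon arm (C11–C12) are held cis by the former oxane, so C12 lies 5-exo to C13; C13 is trigonal in 13, so both ketal epimers converge.

Key step: step 11

Remark: labdane numbering is used for positions; 2-methoxy-1,3-butadiene (7) is treated as purchasable, and would otherwise be made in one operation from commercial 1,3,3-trimethoxybutane (KHSO4, heat).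

Step 1
Reactants: 1 (+)-sclareolide
Product: 2 13,14,15,16-tetranorlabdane-8α,12-diol
Conditions: LiAlH4, THF, 0 °C → rt
Reagents that add atoms: none
Why: Hydride reduction of the γ-lactone should open it to the primary C12 alcohol and the tertiary 8α-alcohol without touching C5, C9 or C10.

Step 2
Reactants: 2 13,14,15,16-tetranorlabdane-8α,12-diol
Product: 3 8α-hydroxy-13,14,15,16-tetranorlabdan-12-yl acetate
Conditions: Ac2O, pyridine, CH2Cl2, rt
Reagents that add atoms: acetic anhydride, CC(=O)OC(C)=O
Why: Acylation should be selective for the primary hydroxyl because the tertiary 8α-hydroxyl is too hindered under these conditions, and the acetate blocks 8,12-ether formation in the next step.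

Step 3
Reactants: 3 8α-hydroxy-13,14,15,16-tetranorlabdan-12-yl acetate
Product: 4 13,14,15,16-tetranorlabd-8(9)-en-12-yl acetate
Conditions: TsOH·H2O (cat.), toluene, 80 °C
Reagents that add atoms: none
Why: Acid-catalysed E1 dehydration under equilibrating conditions should converge on the tetrasubstituted Δ8(9) alkene, the most stable olefin isomer, and the C8 and C9 stereocentres are erased on purpose.

Step 4
Reactants: 4 13,14,15,16-tetranorlabd-8(9)-en-12-yl acetate
Product: 5 7-oxo-13,14,15,16-tetranorlabd-8(9)-en-12-yl acetate
Conditions: Na2CrO4, NaOAc, AcOH/Ac2O, 60 °C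
Reagents that add atoms: sodium chromate, [Na+].[Na+].[O-][Cr](=O)(=O)[O-]
Why: Chromium(VI) allylic oxidation should attack the ring methylene C7, the least hindered allylic CH2, to give the conjugated enone, as is usual for drim-8-ene systems.

Step 5
Reactants: 5 7-oxo-13,14,15,16-tetranorlabd-8(9)-en-12-yl acetate
Product: 6 12-hydroxy-13,14,15,16-tetranorlabd-8(9)-en-7-one
Conditions: K2CO3 (cat.), MeOH, rt
Reagents that add atoms: none
Why: Base-catalysed transesterification should remove the acetate under conditions that leave the tetrasubstituted enone unchanged.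

Step 6
Reactants: 6 12-hydroxy-13,14,15,16-tetranorlabd-8(9)-en-7-one; 7 2-methoxy-1,3-butadiene
Product: 8 12-[(2-methoxybut-3-en-2-yl)oxy]-13,14,15,16-tetranorlabd-8(9)-en-7-one (both epimers at the ketal carbon)
Conditions: PPTS (5 mol %), CH2Cl2, 0 °C; Et3N quench
Reagents that add atoms: none
Why: Acid-catalysed Markovnikov addition of the alcohol to the 2-alkoxydiene (C-protonation, kinetic capture of the oxocarbenium ion at carbon) should give the allylic mixed ketal that carries C13–C16, and its ketal stereocentre does not matter later.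

Step 7
Reactants: 8 12-[(2-methoxybut-3-en-2-yl)oxy]-13,14,15,16-tetranorlabd-8(9)-en-7-one
Product: 9 α-face photoadduct with cyclobutane C8–C15–C14–C9 (8β-Me, C11 β on C9) cis-fused to the oxane C9–C11–C12–O–C13(Me)(OMe)–C14, C7 ketone retained
Conditions: hν (λ ≥ 350 nm, Pyrex), MeCN, solid K2CO3, 0 °C
Reagents that add atoms: none
Why: Intramolecular enone–olefin [2+2] photocycloaddition through the enone triplet should close C9–C14 first (six-membered oxane) and then C8–C15 (straight adduct), and the tether can reach C9 only on the α-face opposite the C10 methyl, which fixes C8, C9 and C14 together.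

Step 8
Reactants: 9 α-face photoadduct (C7 ketone)
Product: 11 Δ6-enol acetate of 9 (7-acetoxy), via potassium enolate 10 (not isolated)
Conditions: KHMDS, THF, −78 °C; then Ac2O
Reagents that add atoms: acetic anhydride, CC(=O)OC(C)=O
Why: C6 is the only enolisable position of the C7 ketone (C8 is quaternary), so deprotonation and O-acylation of the potassium enolate should give a single enol acetate while the ketal is inert to base.

Step 9
Reactants: 11 Δ6-enol acetate of 9
Product: 12 7-acetoxy-Δ6 hydroxy ketone with the C14 acetyl group (C13=O) cis to the C9 2-hydroxyethyl arm on the cyclobutane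
Conditions: PPTS (cat.), acetone/H2O, rt
Reagents that add atoms: water, O
Why: Mild acid hydrolysis of the cyclic mixed ketal should release the C13 methyl ketone and the C12 alcohol from both ketal epimers, leave the enol acetate intact, and keep the cis arrangement, which is also the less hindered configuration at C14.

Step 10
Reactants: 12 7-acetoxy-Δ6 hydroxy ketone
Product: 13 7-acetoxy-Δ6 iodo ketone (C12 iodide, C13 methyl ketone)
Conditions: PPh3, I2, imidazole, CH2Cl2, 0 °C
Reagents that add atoms: iodine, II
Why: Appel-type iodination should convert the primary alcohol (reacting through the open hydroxy ketone form) into the iodide by SN2 at C12 without affecting the ketone or the enol acetate.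

Step 11
Reactants: 13 7-acetoxy-Δ6 iodo ketone
Product: 15 (13S)-13-hydroxy tetracycle as the 7-acetoxy-Δ6 enol acetate (ring D closed, 13-OH exo and anti to C15, 13-Me endo), via alkylsamarium diiodide 14 (not isolated)
Conditions: SmI2 (2.5 eq), HMPA, THF, −78 → −20 °C; aq. NaHCO3
Reagents that add atoms: none
Why: SmI2/HMPA should reduce the primary C12 iodide in two single-electron steps to the alkylsamarium 14, which adds to the C13 methyl ketone; the closest known reaction type is the samarium Barbier cyclisation of ω-iodoalkyl ketones to bicyclic tertiary alcohols. Only ring D is closed, in a 5-exo-trig addition to the carbonyl group, and it is necessarily cis-fused to the cyclobutane because the C9 arm and the C14 acetyl group were fixed cis by the former oxane ring. The new stereocentre C13 is set in this addition: the bulky O–Sm(III)(HMPA)n group should take the convex position anti to C15 and the methyl group the concave one, which is the configuration of 17. Both epimers of the earlier ketal converge here because C13 is trigonal in 13. The step needs chemoselectivity for C13 over C7, and this is secured by keeping C7 as its enol acetate, which does not accept the organosamarium. HMPA should make C–I reduction faster than ketyl formation at C13, so that a cyclobutylcarbinyl ketyl and its ring opening are avoided.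

Step 12
Reactants: 15 (13S)-13-hydroxy tetracycle as the 7-acetoxy-Δ6 enol acetate
Product: 16 6α,7α-epoxy-7β-acetoxy derivative of 15
Conditions: DMDO, acetone, 0 °C
Reagents that add atoms: dimethyldioxirane, CC1(C)OO1
Why: Neutral epoxidation of the electron-rich enol acetate should occur on the α-face because the β-face of C6–C7 is screened by the axial C19 and C20 methyls and the C17 methyl, and the tertiary alcohol is inert to the oxidant.

Step 13
Reactants: 16 6α,7α-epoxy-7β-acetoxy derivative of 15
Product: 17 target, 6β-acetoxy-13-hydroxy tetracyclic 7-ketone (CNP0330581.1)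
Conditions: toluene, 110 °C (base-washed glass)
Reagents that add atoms: none
Why: Thermal enol ester epoxide rearrangement should deliver the acetate carbonyl oxygen to C6 from the β-face through a five-membered dioxolanylium-like transition state, so that C6 is inverted to the axial 6β-acetate while C7 becomes the ketone.

**Compound list**
1 | (+)-sclareolide (8α,12-lactone of the tetranorlabdane acid; 5α-H, 9α-H, 10β-Me) | C1C[C@@]3(C)OC(=O)C[C@@H]3[C@@]2(C)CCCC(C)(C)[C@H]12 | starting material
2 | 13,14,15,16-tetranorlabdane-8α,12-diol | C1C[C@@](C)(O)[C@H](CCO)[C@@]2(C)CCCC(C)(C)[C@H]12 | intermediate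
3 | 8α-hydroxy-13,14,15,16-tetranorlabdan-12-yl acetate | C1C[C@@](C)(O)[C@H](CCOC(C)=O)[C@@]2(C)CCCC(C)(C)[C@H]12 | intermediate
4 | 13,14,15,16-tetranorlabd-8(9)-en-12-yl acetate | C1CC(C)=C(CCOC(C)=O)[C@@]2(C)CCCC(C)(C)[C@H]12 | intermediate
5 | 7-oxo-13,14,15,16-tetranorlabd-8(9)-en-12-yl acetate | C1C(=O)C(C)=C(CCOC(C)=O)[C@@]2(C)CCCC(C)(C)[C@H]12 | intermediate
6 | 12-hydroxy-13,14,15,16-tetranorlabd-8(9)-en-7-one | C1C(=O)C(C)=C(CCO)[C@@]2(C)CCCC(C)(C)[C@H]12 | intermediate
7 | 2-methoxy-1,3-butadiene | COC(=C)C=C | starting material
8 | 12-[(2-methoxybut-3-en-2-yl)oxy]-13,14,15,16-tetranorlabd-8(9)-en-7-one (both ketal epimers) | C1C(=O)C(C)=C(CCOC(C)(OC)C=C)[C@@]2(C)CCCC(C)(C)[C@H]12 | intermediate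
9 | α-face [2+2] adduct: cyclobutane C8–C15–C14–C9 cis-fused to the 13-methoxy-13-methyl oxane C9–C11–C12–O–C13–C14, C7 ketone (both C13 epimers) | C1C(=O)[C@@]2(C)C[C@H]3[C@@]2(CCOC3(C)OC)[C@@]2(C)CCCC(C)(C)[C@H]12 | intermediate
10 | potassium Δ6-enolate of 9 | C1=C([O-])[C@@]2(C)C[C@H]3[C@@]2(CCOC3(C)OC)[C@@]2(C)CCCC(C)(C)[C@H]12.[K+] | intermediate
11 | Δ6-enol acetate of 9 (7-acetoxy) | C1=C(OC(C)=O)[C@@]2(C)C[C@H]3[C@@]2(CCOC3(C)OC)[C@@]2(C)CCCC(C)(C)[C@H]12 | intermediate
12 | 7-acetoxy-Δ6 hydroxy ketone (C14 acetyl cis to the C9 2-hydroxyethyl arm) | C1=C(OC(C)=O)[C@@]2(C)C[C@H](C(C)=O)[C@@]2(CCO)[C@@]2(C)CCCC(C)(C)[C@H]12 | intermediate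
13 | 7-acetoxy-Δ6 iodo ketone (C12 iodide) | C1=C(OC(C)=O)[C@@]2(C)C[C@H](C(C)=O)[C@@]2(CCI)[C@@]2(C)CCCC(C)(C)[C@H]12 | intermediate
14 | C12 alkylsamarium(III) diiodide derived from 13 | C1=C(OC(C)=O)[C@@]2(C)C[C@H](C(C)=O)[C@@]2(CC[Sm](I)I)[C@@]2(C)CCCC(C)(C)[C@H]12 | intermediate
15 | (13S)-13-hydroxy tetracycle as 7-acetoxy-Δ6 enol acetate (13-OH anti to C15) | C1=C(OC(C)=O)[C@@]2(C)C[C@H]3[C@@]2(CC[C@]3(C)O)[C@@]2(C)CCCC(C)(C)[C@H]12 | intermediate
16 | 6α,7α-epoxy-7β-acetoxy derivative of 15 | O5[C@H]1[C@]5(OC(C)=O)[C@@]2(C)C[C@H]3[C@@]2(CC[C@]3(C)O)[C@@]2(C)CCCC(C)(C)[C@H]12 | intermediate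
17 | CNP0330581.1, 6β-acetoxy-13-hydroxy tetracyclic 7-ketone | CC(=O)O[C@@H]1C(=O)[C@@]2(C)C[C@H]3[C@@]2(CC[C@]3(C)O)[C@@]2(C)CCCC(C)(C)[C@H]12 | target

**Step count**
Total steps: 13. Longest linear sequence: 13 steps (1 → 17).

**Steps most likely to fail**

Step 11. The addition at C13 may show poor facial selectivity, or the C12 organosamarium may be protonated before it closes the ring. The fallback replaces the halide Barbier closure by a two-carbonyl reductive coupling followed by deoxygenation. It sets out from 12, which would be oxidised with Dess–Martin periodinane to the keto aldehyde F1. SmI2 in THF/t-BuOH at −78 °C should then form the aldehyde ketyl, which adds to the C13 ketone; the Sm(III)-bridged diolate should lie on the convex face and give the cis-12,13-diol F2. Selective acylation of the secondary hydroxyl with phenyl chlorothionoformate and pyridine would give the phenyl thionocarbonate F3, and Barton–McCombie reduction (Bu3SnH, AIBN, toluene, 80 °C) would return to the route at 15.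

Step 13. Traces of acid may divert the epoxy acetate into opening with retention at C6, or the acyloxy shift may be slow at the congested β-face of C6. The fallback sets out from 16: mild methanolysis (K2CO3, MeOH, 0 °C) should cleave the acetate and collapse the epoxy alkoxide to the 6α-hydroxy 7-ketone F4 with retention at C6. A Mitsunobu reaction with acetic acid (PPh3, DIAD, toluene) would then invert C6 and return to the route at 17; the tertiary 13-hydroxyl does not react.

Step 6. The alcohol may be captured at the far end of the allylic oxocarbenium ion (1,4-addition), or the allylic ketal may be lost under the protic acid during isolation. The fallback builds the same ketal from the ketone side under aprotic conditions. It sets out from 6, which would be silylated (TMSCl, imidazole) to the trimethylsilyl ether F5. TMSOTf-catalysed ketalisation of methyl vinyl ketone with F5 and methoxytrimethylsilane (CH2Cl2, −78 °C) would then return to the route at 8.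

**Further compounds**
F1 | step 11 | 7-acetoxy-Δ6 keto aldehyde (C12 aldehyde, C13 methyl ketone) | C1=C(OC(C)=O)[C@@]2(C)C[C@H](C(C)=O)[C@@]2(CC=O)[C@@]2(C)CCCC(C)(C)[C@H]12
F2 | step 11 | cis-12,13-diol of the ring-D-closed 7-acetoxy-Δ6 tetracycle (both hydroxyls anti to C15) | C1=C(OC(C)=O)[C@@]2(C)C[C@H]3[C@@]2(C[C@H](O)[C@]3(C)O)[C@@]2(C)CCCC(C)(C)[C@H]12
F3 | step 11 | 12-O-phenoxythiocarbonyl derivative of F2 | C1=C(OC(C)=O)[C@@]2(C)C[C@H]3[C@@]2(C[C@H](OC(=S)Oc4ccccc4)[C@]3(C)O)[C@@]2(C)CCCC(C)(C)[C@H]12
F4 | step 13 | 6α,13-dihydroxy tetracyclic 7-ketone (6-epi-deacetyl target) | O[C@H]1C(=O)[C@@]2(C)C[C@H]3[C@@]2(CC[C@]3(C)O)[C@@]2(C)CCCC(C)(C)[C@H]12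
F5 | step 6 | 12-(trimethylsilyloxy)-13,14,15,16-tetranorlabd-8(9)-en-7-one | C1C(=O)C(C)=C(CCO[Si](C)(C)C)[C@@]2(C)CCCC(C)(C)[C@H]12
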